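The ten-membered ring is cut at C9–C10 and the chain at C7–C8. The feature exploited is the C6–C7–C8 array: O6 and O8 stand 1,3-anti about C7, O8 is acylated by methacrylic acid (oxidised methacrolein) and O6 belongs to the γ-lactone ring O6/C6/C7/C11/C12. One flask therefore unites the C7 enolate of an acyclic C6 enone, (R)-glyceraldehyde acetonide (C8 plus masked C9) and methacrolein: aldol addition, internal hydride transfer to C6 that leaves the O8 methacrylate, then lactone closure. The precursor is a 4E enone carrying the C10 (Z)-iodoenoate, a phenylthio mask on C13 and a free C12 carboxyl.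

Key step: step 7

Remarks on the chemistry (corrections and assumptions, one line each)
- Numbering: germacrane numbers (C1–C15) are used for all intermediates; C12 is the lactone carbonyl carbon, C13 the exocyclic methylene carbon, C14 the ester carbon on C10. Compound 10 is the precursor of the key step and 16 its product.
- C11: a thiol adds to the itaconate unit without facial control, so the precursor cannot be obtained as one C11 configuration, and none is needed because step 8 removes this centre. Compounds 3 and 8–10 are racemic at C11, 13–17 are C11 epimer pairs, and their SMILES leave C11 (and sulfur in 17) undefined.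
- C12: the carboxyl is kept as the free acid, not as an alkyl ester, because the aldolate oxygen O8 is as well placed as O6 to lactonise on an ester (five-membered ring through C7 and C11). As a lithium carboxylate C12 is inert until acid is added after O8 has been acylated, C11–H is not acidic (no loss of thiolate), and the organolithium of step 4 does not attack it.
- Order after the key step: the sulfide is oxidised and eliminated before periodic acid is used (which would oxidise sulfur) and before ring closure (so that the ten-membered 1,5-diene is never heated).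
- Catalyst: SmI2 is allowed to reduce methacrolein before it meets the substrate, so that only trivalent samarium is present with the iodoenoate and the enone.
- Assumption: ring closure in step 10 is taken to give the 9S carbinol; a correction is given among the fallbacks.

Step 1
Reactants: 1 itaconic anhydride
Product: 2 4-[methoxy(methyl)amino]-2-methylidene-4-oxobutanoic acid
Conditions: MeNHOMe·HCl (1.05 equiv), pyridine (2.2 equiv), CH2Cl2, −10 °C → rt; dilute HCl wash
Reagents that add atoms: N,O-dimethylhydroxylamine hydrochloride, CNOC.Cl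
Why: Anhydride aminolysis should go to the unconjugated, less hindered C6 carbonyl (the C12 carbonyl is deactivated by conjugation with the exocyclic alkene), giving the C6 Weinreb amide and leaving C12 as the free acid; no stereocentre is formed.

Step 2
Reactants: 2 4-[methoxy(methyl)amino]-2-methylidene-4-oxobutanoic acid
Product: 3 4-[methoxy(methyl)amino]-4-oxo-2-[(phenylsulfanyl)methyl]butanoic acid (racemic at C11)
Conditions: PhSH (1.2 equiv), Et3N (0.2 equiv), THF, 50 °C
Reagents that add atoms: thiophenol, Sc1ccccc1
Why: Base-catalysed thia-Michael addition to the 2-substituted acrylic acid masks the C11=C13 alkene as the C13 phenyl sulfide; the new C11 centre forms as a racemate, which is accepted because step 8 erases it.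

Step 3
Reactants: 4 pent-4-yn-1-ol
Product: 6 (E)-5-iodo-4-methylpent-4-en-1-ol, via alkenylalane 5 (not isolated)
Conditions: AlMe3 (3.0 equiv), Cp2ZrCl2 (0.25 equiv), CH2Cl2, 0 °C → rt; then I2 (1.2 equiv), THF, −30 → 0 °C
Reagents that add atoms: trimethylaluminium, C[Al](C)C; iodine, II
Why: Negishi zirconium-catalysed carboalumination adds methyl and aluminium syn across the alkyne (methyl to the internal carbon, C4), and iodinolysis of the C5–Al bond with retention fixes the 4E alkene.

Step 4
Reactants: 6 (E)-5-iodo-4-methylpent-4-en-1-ol; 3 4-[methoxy(methyl)amino]-4-oxo-2-[(phenylsulfanyl)methyl]butanoic acid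
Product: 8 (E)-9-hydroxy-6-methyl-4-oxo-2-[(phenylsulfanyl)methyl]non-5-enoic acid (racemic at C11), via dilithio alkenyl alkoxide 7 (not isolated)
Conditions: 6 (1.3 equiv): MeLi (1.3 equiv) then t-BuLi (2.6 equiv), Et2O, −78 °C; add to 3 pre-treated with LiN(SiMe3)2 (1.0 equiv) in THF, −78 → −30 °C; aq. HCl to pH 3
Reagents that add atoms: none
Why: Iodine–lithium exchange proceeds with retention of alkene geometry and the alkenyllithium adds once to the Weinreb amide (Weinreb ketone synthesis through the chelated tetrahedral adduct), while the C12 lithium carboxylate should be neither attacked nor enolised at this temperature.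

Step 5
Reactants: 8 (E)-9-hydroxy-6-methyl-4-oxo-2-[(phenylsulfanyl)methyl]non-5-enoic acid
Product: 9 (E)-6-methyl-4,9-dioxo-2-[(phenylsulfanyl)methyl]non-5-enoic acid (racemic at C11)
Conditions: Dess–Martin periodinane (1.2 equiv), CH2Cl2, 0 °C → rt
Reagents that add atoms: none
Why: Dess–Martin oxidation takes the primary C1 alcohol to the aldehyde under anhydrous conditions without over-oxidation and should tolerate the sulfide, the enone and the free acid.

Step 6
Reactants: 9 (E)-6-methyl-4,9-dioxo-2-[(phenylsulfanyl)methyl]non-5-enoic acid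
Product: 10 (5E,9Z)-10-iodo-11-methoxy-6-methyl-4,11-dioxo-2-[(phenylsulfanyl)methyl]undeca-5,9-dienoic acid (racemic at C11)
Conditions: Ph3P=CHCO2Me (1.6 equiv), N-iodosuccinimide (1.6 equiv), CH2Cl2, −20 °C; then 9 with i-Pr2NEt (1.05 equiv), −20 °C → rt; aq. citric acid
Reagents that add atoms: methyl (triphenyl-λ5-phosphanylidene)acetate, COC(=O)C=P(c1ccccc1)(c1ccccc1)c1ccccc1; N-iodosuccinimide, O=C1CCC(=O)N1I
Why: Wittig olefination with the α-iodo stabilised ylide made in the flask reacts only at the aldehyde and, as stabilised ylides do, places the ester trans to the C2 chain, which is the (Z)-iodoenoate (iodine cis to C2) needed for ring closure at C10.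

Step 7
Reactants: 10 (5E,9Z)-10-iodo-11-methoxy-6-methyl-4,11-dioxo-2-[(phenylsulfanyl)methyl]undeca-5,9-dienoic acid; 11 (R)-glyceraldehyde acetonide; 12 methacrolein
Product: 16 (6R,7S,8S)-γ-lactone carrying the O8 methacrylate, the (R)-dioxolane on C8 and the iodoenoate chain (C11 epimers), via carboxylate enolate 13 (not isolated), via aldol adduct 14 (not isolated), via hydroxy acid methacrylate 15 (not isolated)
Conditions: lithium 2,2,6,6-tetramethylpiperidide (2.1 equiv), THF, −78 °C; 11 (1.05 equiv), −78 °C; then SmI2 (0.3 equiv) pre-stirred with 12 (8 equiv) in THF until the blue colour is gone, −78 → −20 °C; then 1 M HCl to pH 2–3, 0 °C → rt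
Reagents that add atoms: none
Why: Two equivalents of the lithium amide give the C12 carboxylate and the C7 enolate 13, which adds to 11 through a closed chair transition state to the aldolate 14; trivalent samarium then holds O8 as its hemiacetal with 12, the hemiacetal hydrogen passes to C6 through a six-membered chair so that the hemiacetal carbon becomes the O8 methacrylate (15), and acidification lets the freed C6 hydroxyl close on C12. The closest known reactions are the lithium aldol–Tishchenko reaction and the samarium-catalysed Evans–Tishchenko reduction of β-hydroxy ketones to anti-1,3-diol monoesters, here run with two different aldehydes. The γ-lactone closes by 5-exo-trig attack of O6 on the C12 carboxyl. C8 is set by Felkin–Anh addition anti to the dioxolane oxygen of (R)-11, C7 by the (E)-enolate in the chair aldol transition state (7,8-anti), and C6 by the internal hydride transfer with the C9 and C11 branches equatorial (6,8-anti, hence the trans-lactone). The step needs enolisation at C7 only, reduction at C6 only and lactonisation through O6 rather than O8: C5 is vinylic, C11–H next to a carboxylate is not acidic, methacrolein has no α-hydrogen, the hydride can reach only C6 within the chelate, and the C12 carboxylate is no electrophile until acid is added, by which time O8 is acylated. A syn aldolate, whose C11 branch would be axial in the hydride-transfer chair, should be reduced more slowly and is expected to be lost by retro-aldol cleavage instead of contaminating 16.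

Step 8
Reactants: 16 (6R,7S,8S)-γ-lactone carrying the O8 methacrylate, the (R)-dioxolane on C8 and the iodoenoate chain
Product: 18 (6R,7S,8S)-α-methylene-γ-lactone carrying the O8 methacrylate, the (R)-dioxolane on C8 and the iodoenoate chain, via sulfoxide 17 (not isolated)
Conditions: mCPBA (1.0 equiv), CH2Cl2, −78 °C; NaHCO3 wash; then toluene, BHT (cat.), 100 °C
Reagents that add atoms: none
Why: Sulfide-to-sulfoxide oxidation at −78 °C should outpace epoxidation of the C4=C5 alkene, and the thermal syn-elimination of the sulfoxide can take only C11–H, which unveils the C11=C13 methylene on the still acyclic lactone and removes the unassigned C11 centre.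

Step 9
Reactants: 18 (6R,7S,8S)-α-methylene-γ-lactone carrying the O8 methacrylate, the (R)-dioxolane on C8 and the iodoenoate chain
Product: 20 (6R,7S,8S)-C9 aldehyde (α-methylene-γ-lactone with O8 methacrylate and iodoenoate chain), via diol 19 (not isolated)
Conditions: H5IO6 (2.0 equiv), EtOAc, 0 °C → rt
Reagents that add atoms: none
Why: Periodic acid hydrolyses the terminal acetonide and cleaves the resulting 1,2-diol (Malaprade glycol cleavage) in one operation, cutting off the sacrificial carbon and leaving C9 as the aldehyde, while the non-basic medium should leave C8 untouched and no sulfide remains to be oxidised.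

Step 10
Reactants: 20 (6R,7S,8S)-C9 aldehyde
Product: 21 target, methyl (3aS,4S,5S,6E,10E,11aR)-5-hydroxy-10-methyl-3-methylidene-4-[(2-methylprop-2-enoyl)oxy]-2-oxo-2,3,3a,4,5,8,9,11a-octahydrocyclodeca[b]furan-6-carboxylate
Conditions: CrCl2 (8 equiv), NiCl2 (2 mol %), degassed DMF, rt, slow addition to 2 mM; aq. NH4Cl
Reagents that add atoms: none
Why: In this Nozaki–Hiyama–Kishi reaction nickel-catalysed insertion into the C10–I bond and transfer to chromium give an alkenyl trivalent chromium species that adds only to the aldehyde with retention of the C1=C10 geometry, closing the ten-membered ring at C9–C10; C9 is set under ring control, C10 approaching anti to the C8–O bond in the rotamer that the lactone-bearing chain allows, which is expected to give the 9S carbinol trans to O8.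

Compound list
1 | itaconic anhydride (3-methylideneoxolane-2,5-dione) | C=C1CC(=O)OC1=O | starting material
2 | 4-[methoxy(methyl)amino]-2-methylidene-4-oxobutanoic acid (C6 Weinreb amide, C12 acid) | C=C(CC(=O)N(C)OC)C(=O)O | intermediate
3 | 4-[methoxy(methyl)amino]-4-oxo-2-[(phenylsulfanyl)methyl]butanoic acid, racemic at C11 | OC(=O)C(CSc1ccccc1)CC(=O)N(C)OC | intermediate
4 | pent-4-yn-1-ol | C#CCCCO | starting material
5 | dimethyl{(E)-5-[(dimethylalumanyl)oxy]-2-methylpent-1-en-1-yl}alumane (alkenylalane) | C[Al](C)/C=C(\C)CCCO[Al](C)C | intermediate (not isolated)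
6 | (E)-5-iodo-4-methylpent-4-en-1-ol | I/C=C(\C)CCCO | intermediate
7 | lithium (E)-5-lithio-4-methylpent-4-en-1-olate | [Li]/C=C(\C)CCCO[Li] | intermediate (not isolated)
8 | (E)-9-hydroxy-6-methyl-4-oxo-2-[(phenylsulfanyl)methyl]non-5-enoic acid, racemic at C11 | OC(=O)C(CSc1ccccc1)CC(=O)/C=C(\C)CCCO | intermediate
9 | (E)-6-methyl-4,9-dioxo-2-[(phenylsulfanyl)methyl]non-5-enoic acid, racemic at C11 | OC(=O)C(CSc1ccccc1)CC(=O)/C=C(\C)CCC=O | intermediate
10 | (5E,9Z)-10-iodo-11-methoxy-6-methyl-4,11-dioxo-2-[(phenylsulfanyl)methyl]undeca-5,9-dienoic acid, racemic at C11 (key-step precursor) | OC(=O)C(CSc1ccccc1)CC(=O)/C=C(\C)CC/C=C(\I)C(=O)OC | intermediate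
11 | (R)-2,2-dimethyl-1,3-dioxolane-4-carbaldehyde ((R)-glyceraldehyde acetonide) | O=C[C@H]1COC(C)(C)O1 | starting material
12 | methacrolein (2-methylprop-2-enal) | C=C(C)C=O | starting material
13 | dilithium salt of 10: C12 carboxylate and C6(O)=C7 (E)-enolate, racemic at C11 | [Li]OC(=O)C(CSc1ccccc1)/C=C(/O[Li])\C=C(/C)CC/C=C(\I)C(=O)OC | intermediate (not isolated)
14 | (3R,5E,9Z)-3-{(S)-[(4R)-2,2-dimethyl-1,3-dioxolan-4-yl](hydroxy)methyl}-10-iodo-11-methoxy-6-methyl-4,11-dioxo-2-[(phenylsulfanyl)methyl]undeca-5,9-dienoic acid (7R,8S in germacrane numbering; C11 epimers; present as its dilithium salt) | O[C@H]([C@H]1COC(C)(C)O1)[C@@H](C(CSc2ccccc2)C(=O)O)C(=O)/C=C(\C)CC/C=C(\I)C(=O)OC | intermediate (not isolated)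
15 | (3S,4R,5E,9Z)-3-{(S)-[(4R)-2,2-dimethyl-1,3-dioxolan-4-yl][(2-methylprop-2-enoyl)oxy]methyl}-4-hydroxy-10-iodo-11-methoxy-6-methyl-11-oxo-2-[(phenylsulfanyl)methyl]undeca-5,9-dienoic acid (6R,7S,8S; C11 epimers) | C=C(C)C(=O)O[C@H]([C@H]1COC(C)(C)O1)[C@@H](C(CSc2ccccc2)C(=O)O)[C@H](O)/C=C(\C)CC/C=C(\I)C(=O)OC | intermediate (not isolated)
16 | methyl (2Z,6E)-7-[(2R,3S)-3-{(S)-[(4R)-2,2-dimethyl-1,3-dioxolan-4-yl][(2-methylprop-2-enoyl)oxy]methyl}-5-oxo-4-[(phenylsulfanyl)methyl]oxolan-2-yl]-2-iodo-6-methylhepta-2,6-dienoate (6R,7S,8S; oxolane C4 = C11, both epimers; key-step product) | C=C(C)C(=O)O[C@H]([C@H]1COC(C)(C)O1)[C@H]2C(CSc3ccccc3)C(=O)O[C@@H]2/C=C(\C)CC/C=C(\I)C(=O)OC | intermediate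
17 | sulfoxide of 16, [(benzenesulfinyl)methyl] on C11 (6R,7S,8S; mixture at C11 and at sulfur) | C=C(C)C(=O)O[C@H]([C@H]1COC(C)(C)O1)[C@H]2C(CS(=O)c3ccccc3)C(=O)O[C@@H]2/C=C(\C)CC/C=C(\I)C(=O)OC | intermediate (not isolated)
18 | methyl (2Z,6E)-7-[(2R,3S)-3-{(S)-[(4R)-2,2-dimethyl-1,3-dioxolan-4-yl][(2-methylprop-2-enoyl)oxy]methyl}-4-methylidene-5-oxooxolan-2-yl]-2-iodo-6-methylhepta-2,6-dienoate | C=C(C)C(=O)O[C@H]([C@H]1COC(C)(C)O1)[C@H]2C(=C)C(=O)O[C@@H]2/C=C(\C)CC/C=C(\I)C(=O)OC | intermediate
19 | methyl (2Z,6E)-7-[(2R,3S)-3-{(1S,2R)-2,3-dihydroxy-1-[(2-methylprop-2-enoyl)oxy]propyl}-4-methylidene-5-oxooxolan-2-yl]-2-iodo-6-methylhepta-2,6-dienoate | C=C(C)C(=O)O[C@H]([C@H](O)CO)[C@H]2C(=C)C(=O)O[C@@H]2/C=C(\C)CC/C=C(\I)C(=O)OC | intermediate (not isolated)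
20 | methyl (2Z,6E)-2-iodo-6-methyl-7-[(2R,3S)-4-methylidene-3-{(1S)-1-[(2-methylprop-2-enoyl)oxy]-2-oxoethyl}-5-oxooxolan-2-yl]hepta-2,6-dienoate (C9 aldehyde) | C=C(C)C(=O)O[C@H](C=O)[C@H]2C(=C)C(=O)O[C@@H]2/C=C(\C)CC/C=C(\I)C(=O)OC | intermediate
21 | methyl (3aS,4S,5S,6E,10E,11aR)-5-hydroxy-10-methyl-3-methylidene-4-[(2-methylprop-2-enoyl)oxy]-2-oxo-2,3,3a,4,5,8,9,11a-octahydrocyclodeca[b]furan-6-carboxylate (6R,7S,8S,9S in germacrane numbering) | C=C(C)C(=O)O[C@H]1[C@H]2C(=C)C(=O)O[C@@H]2/C=C(\C)CC/C=C(/C(=O)OC)[C@@H]1O | target

Total step count: 10. Longest linear sequence: 9 steps (1 → 2 → 3 → 8 → 9 → 10 → 16 → 18 → 20 → 21).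

Steps most likely to fail

Step 7. The lithium aldol may leak into the 7,8-syn or anti-Felkin series. The aldolate may also revert and hand the enolate to methacrolein, or the methacryloyl group may migrate from O8 to O6 before the acid quench so that the wrong oxygen lactonises. The fallback is stepwise and uses boron in place of lithium. It sets out from 10, which Me3SiCHN2 in toluene/MeOH converts into the C12 methyl ester of 10 F1. The (E)-enol dicyclohexylborinate of F1 ((c-Hex)2BCl, Et3N, Et2O, −78 → 0 °C) should add to 11 in the anti sense and give, after a non-oxidative work-up and purification, the anti aldol adduct F2. SmI2 (0.3 equiv, pre-stirred with 12) in THF at −10 °C then carries out the Evans–Tishchenko reduction of F2 under neutral conditions. The C6 oxygen closes on the C12 methyl ester (completed with PPTS if required), and the route is rejoined at 16.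

Step 10. The aldehyde may be attacked on the wrong face, since the open-chain Felkin preference of an α-acyloxy aldehyde points to 9R and ring control may not override it; cyclodimerisation may also compete. The fallback sets out from 20 and accepts the closure as it comes. The 9R epimer of the target F3 is oxidised with Dess–Martin periodinane (NaHCO3, CH2Cl2) to the C9 ketone F4. F4 is then reduced under reagent control by a Corey–Bakshi–Shibata reduction with catecholborane at −78 °C, using the (S)-oxazaborolidine if the alkenyl carbon C10 acts as the large group and its antipode otherwise. Catecholborane at −78 °C should leave the α-methylene lactone and the methacrylate alone, and the route is rejoined at 21.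

Step 4. Addition may stall or lose selectivity because the alkoxide-bearing alkenyllithium and the lithium carboxylate aggregate or dissolve poorly, and quenching of the organolithium by proton transfer may compete. The fallback uses protected partners and sets out from 6 and 3. TBSCl and imidazole convert 6 into the silyl ether (E)-tert-butyl[(5-iodo-4-methylpent-4-en-1-yl)oxy]dimethylsilane F5. tert-Butyl 2,2,2-trichloroacetimidate with catalytic BF3·OEt2 converts 3 into the tert-butyl ester of 3 F6. Lithiation of F5 (t-BuLi, Et2O, −78 °C) and addition to F6 should give the protected enone F7. CF3CO2H in wet CH2Cl2 with anisole then removes the silyl ether and the tert-butyl ester together, and the route is rejoined at 8.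

Further compounds
F1 | step 7 | methyl ester of 10, dimethyl (5E,9Z)-10-iodo-6-methyl-4-oxo-2-[(phenylsulfanyl)methyl]undeca-5,9-dienedioate, racemic at C11 | COC(=O)C(CSc1ccccc1)CC(=O)/C=C(\C)CC/C=C(\I)C(=O)OC
F2 | step 7 | anti aldol adduct, methyl ester of 14 (7R,8S; C11 epimers) | O[C@H]([C@H]1COC(C)(C)O1)[C@@H](C(CSc2ccccc2)C(=O)OC)C(=O)/C=C(\C)CC/C=C(\I)C(=O)OC
F3 | step 10 | 9R epimer of 21 | C=C(C)C(=O)O[C@H]1[C@H]2C(=C)C(=O)O[C@@H]2/C=C(\C)CC/C=C(/C(=O)OC)[C@H]1O
F4 | step 10 | C9 ketone corresponding to 21 | C=C(C)C(=O)O[C@H]1[C@H]2C(=C)C(=O)O[C@@H]2/C=C(\C)CC/C=C(/C(=O)OC)C1=O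
F5 | step 4 | (E)-tert-butyl[(5-iodo-4-methylpent-4-en-1-yl)oxy]dimethylsilane | I/C=C(\C)CCCO[Si](C)(C)C(C)(C)C
F6 | step 4 | tert-butyl 4-[methoxy(methyl)amino]-4-oxo-2-[(phenylsulfanyl)methyl]butanoate, racemic at C11 | CC(C)(C)OC(=O)C(CSc1ccccc1)CC(=O)N(C)OC
F7 | step 4 | tert-butyl (E)-9-[(tert-butyldimethylsilyl)oxy]-6-methyl-4-oxo-2-[(phenylsulfanyl)methyl]non-5-enoate, racemic at C11 | CC(C)(C)OC(=O)C(CSc1ccccc1)CC(=O)/C=C(\C)CCCO[Si](C)(C)C(C)(C)C
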